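## Structural features

Compound 15 is a flavanone. Benzene ring A is fused along C4a–C8a to the dihydropyranone ring C (O1, C2, C3, C4), and ring C carries the 4-hydroxyphenyl ring B on C2. Ring A is substituted everywhere except C6: a hydroxyl on C5 hydrogen-bonded to the C4 carbonyl, a geranyl ether on O7, and a carbon-bound geranyl chain on C8 next to the ring oxygen. C2 (S) is the only stereocentre, so no neighbouring centre can relay configuration to it. It is benzylic, bound to O1 and β to the C4 carbonyl, so base can scramble it by opening ring C to the 2'-hydroxychalcone, and acid can ionise C2–O1 with help from the para-oxygenated ring B. The two geranyl groups bring four trisubstituted alkenes (both 2,3-double bonds E) and an allyl aryl ether. These exclude strong protic or Lewis acids, hydrogenation and oxidants, and they limit heating. The real difficulty is twofold: telling apart three oxygens and one ring carbon of a phloroglucinol, and fixing C2 in a way that cannot leak through the chalcone. The key step exploits the fact that C3 and C4 can both be carried as alkene carbons: C4 as the silyloxy-bearing carbon of a 1-silyloxyvinyl group on C4a, and C3 as the inner carbon of a vinyl group on the preformed C2 centre. Metathesis then forms C3=C4 and closes ring C without touching any bond to C2.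

## Logic of the disconnections

**15 from 14.** No skeletal bond is cut; three Si–O bonds are traced back (the enol ether at C4 and the silyl ethers on O5 and O4'). They are cut last because one buffered fluoride treatment removes all three without touching the allyl aryl ether, the four trisubstituted alkenes or C2–O1. The gain is that the base-labile β-aryloxy ketone exists only in the final flask. The demand is that the enolate released at C3/C4 is protonated before it can expel the C8a oxygen.

**14 from 13.** The C3=C4 bond of ring C is cut (retro-metathesis), leaving a 1-silyloxyvinyl group on C4a and a vinyl group on C2. It is the one ring C bond whose formation involves neither C2 nor a carbonyl enolate. The precursor is a plain aryl ether of ring A with C2 already in place. The forward step must make the ruthenium alkylidene choose the enol ether over five other alkenes, above all the nearer alkene of the C8 chain.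

**13 from 12.** The enol O–Si bond is cut, returning the methyl ketone on C4a. This places the enol ether one step before its use, so it is never carried through other chemistry. The demand is an enolisation that neither ionises C2–O1 nor removes the C2 hydrogen.

**12 from 6 and 10 (through 11).** O1–C2 is cut. It is the only bond joining the ring A and ring B halves, it forms by substitution at an allyl terminus, and the stereocentre appears in the same step under catalyst control. The gain is two achiral fragments of similar size and a convergent route. The forward step must give the branched ether, one face, and O- rather than C-attack, with a hindered and chelated aryloxide.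

**10 from 9.** The acyl C–O bond of the carbonate is cut. The leaving group for the allylic substitution is attached last; the demand is only a clean acylation of a primary allylic alcohol.

**9 from 8.** The ester C–OMe bond is cut (alcohol back to ester oxidation level). The E alkene is thereby bought ready-made; the reduction must be 1,2-selective and spare the aryl silyl ether.

**8 from 7.** The O4'–Si bond is cut, giving a commercial phenol. A silyl ether is chosen so that it falls in the same fluoride operation as the others.

**6 from 5.** The O–Si bond on the future O5 is cut. This leaves one free hydroxyl, the future O1, for step 7. The silylation must choose the hydroxyl flanked by hydrogen over the one flanked by the C-geranyl chain.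

**5 from 3 and 4.** The O7–C bond of the geranyl ether is cut. The para-hydroxyl is the only one not chelated to the acetyl group, so it can be alkylated selectively. The demand is O- rather than C-alkylation and no allylic transposition.

**3 from 1 and 2.** The C8–C1' bond of the C-geranyl chain is cut. The two free ring carbons of 1 are equivalent, so only one mono-C-alkylated product exists. The forward step must favour carbon over oxygen and mono- over dialkylation.

## Other disconnections considered

**Alternative 1:** The cut is C2–C3, so that ring C and C2 arise together. The racemic enol acetal A1, 8-geranyl-7-(geranyloxy)-4-methylene-5-(triisopropylsilyloxy)-2-[4-(triisopropylsilyloxy)phenyl]-4H-1,3-benzodioxine, would be opened by a chiral aluminium Lewis acid prepared from AlMe3 and a 3,3'-disubstituted BINOL. The resulting aluminium enolate and O1-aryl oxocarbenium ion would recombine at carbon (Petasis–Ferrier rearrangement) to A2, (2S)-8-geranyl-7-(geranyloxy)-5,4'-bis(triisopropylsilyloxy)flavanone.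
- In favour: ring, bond and stereocentre come in one operation from a precursor whose own configuration does not matter. No ruthenium is involved, so there is no competition among alkenes; on this point it is better than the chosen plan. A2 is one fluoride step from 15, equal to the chosen endgame.
- Against: face selection would rest on a chiral aluminate acting on a planar oxocarbenium ion, for which no established enantioselective counterpart exists. The chosen plan fixes C2 with a catalytic reaction type of known scope. The acetal can also ionise with the phenolic O1 as leaving group, which is unproductive. A strong Lewis acid is what the allyl aryl ether and the trisubstituted alkenes tolerate least, and the aluminium-chelated product could undergo retro-oxa-Michael opening.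
- Comparison: both plans carry C4 as an enol derivative on C4a. Here C2 is planar at the decisive moment; in the chosen plan it is a preformed tetrahedral centre that the ring closure does not touch. A1 needs the same three regiochemical differentiations of ring A, at the carboxylic acid oxidation level, plus acetalisation and carbonyl methylenation. The step count is therefore about equal, not lower.

**Alternative 2:** The cut runs through ring A: C7–C8, C8a–C4a and C6–C7. Heating 3-(methoxymethoxy)cyclobut-2-en-1-one A3 with the siloxyalkyne A4, triisopropyl{[(4E)-5,9-dimethyldeca-4,8-dien-1-yn-1-yl]oxy}silane, would give the phenol A5, 2-geranyl-5-(methoxymethoxy)-3-(triisopropylsilyloxy)phenol (Danheiser benzannulation). The sequence is four-electron ring opening to a vinylketene, [2+2] addition to the alkyne, a second ring opening and 6π closure.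
- In favour: the C-geranyl group and three differently masked oxygens are placed by the connectivity of the reactants alone. On this point it is better than steps 1–3 of the chosen plan, which rely on site selectivity. The cascade is neutral and metal-free, equal in mildness toward the alkenes apart from the higher temperature.
- Against: it builds a ring that can be bought as 1. It leaves C4a unsubstituted and says nothing about C4, ring C or C2, so the central problem still needs another disconnection. A3 and A4 each need several steps, and an acid-labile acetal returns on O5.
- Comparison: clearly longer. It is better seen as a possible source of a ring A building block than as a competing strategy.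

**Alternative 3:** The cut is C4a–C5: ring A is closed last onto a preformed chiral ring C. On heating, the tert-butyl β-keto ester A6, tert-butyl 4-{(2S)-2-[4-(tert-butyldimethylsilyloxy)phenyl]-4-oxo-3,4-dihydro-2H-pyran-6-yl}-4-geranyl-3-oxobutanoate, would lose its tert-butoxy group as the alcohol. The acylketene formed would acylate the nucleophilic α-carbon of the vinylogous ester (C4a), and enolisation would aromatise ring A to A7, (2S)-8-geranyl-5,7-dihydroxy-4'-(tert-butyldimethylsilyloxy)flavanone.
- In favour: C2 would be set early on a small dihydropyranone by well-developed asymmetric hetero-Diels–Alder chemistry. That is probably more secure than etherification of the hindered aryloxide in step 7, so the alternative is better there. The ring A oxygens emerge unprotected and the C8 chain position is fixed by construction, better than step 1. The O7 geranylation that must follow relies on the same acidity difference as step 2, so it is equal.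
- Against: the acylketene can be captured at oxygen instead of carbon. The thermolysis needs about 100 °C or more on a β-alkoxy enone whose C2–O1 bond can eliminate, which endangers the enantiomeric purity; the chosen key step runs at 40 °C. The side chain of A6 has three acidic positions, so the regiochemical problem of geranylation is moved, not removed.
- Comparison: A7 is one O-alkylation and one desilylation from 15, but A6 is long to assemble, so the route would most likely exceed ten steps. Both plans keep C2 intact once made; this one exposes it to more forcing conditions.

Key step: step 9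

Remark: "geranyl" means (2E)-3,7-dimethylocta-2,6-dien-1-yl. Compounds 1, 2, 4 and 7 are taken as commercial. The sense of induction assigned to the ligand in step 7 rests on the accepted facial model for this catalyst class; the mirror-image ligand is the remedy if a model reaction shows the opposite sense.

## Route

Step 1
Reactants: 1 2,4,6-trihydroxyacetophenone; 2 geranyl bromide
Product: 3 1-(3-geranyl-2,4,6-trihydroxyphenyl)ethanone
Conditions: DBU, THF, 0 °C → rt (1 in 1.5-fold excess)
Reagents that add atoms: none
Why: C-alkylation of an acylphloroglucinol anion with an allylic bromide; the soft ring carbon between two hydroxyls attacks by SN2 and the E geometry of the chain is kept. The two free ring carbons of 1 are equivalent, and an excess of 1 limits dialkylation.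

Step 2
Reactants: 3 1-(3-geranyl-2,4,6-trihydroxyphenyl)ethanone; 4 geraniol
Product: 5 1-[3-geranyl-4-(geranyloxy)-2,6-dihydroxyphenyl]ethanone
Conditions: PPh3, DIAD, THF, 0 °C → rt
Reagents that add atoms: none
Why: Mitsunobu etherification; the para-hydroxyl is the most acidic and the only one not tied up in a hydrogen bond to the acetyl group, so it alone is alkylated. The primary allylic oxyphosphonium is displaced by SN2 at oxygen, which avoids the C-alkylation that a base and allylic halide would risk.

Step 3
Reactants: 5 1-[3-geranyl-4-(geranyloxy)-2,6-dihydroxyphenyl]ethanone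
Product: 6 1-[3-geranyl-4-(geranyloxy)-2-hydroxy-6-(triisopropylsilyloxy)phenyl]ethanone
Conditions: TIPSOTf (1.05 equiv), 2,6-lutidine, CH2Cl2, −78 → 0 °C
Reagents that add atoms: triisopropylsilyl triflate, CC(C)[Si](OS(=O)(=O)C(F)(F)F)(C(C)C)C(C)C
Why: Silylation of a phenol; the bulky silyl group goes to the hydroxyl flanked by hydrogen, not the one shielded by the C-geranyl chain, and the remaining hydroxyl is then locked in a strong hydrogen bond. Lutidine keeps the medium non-acidic for the alkenes and the allyl aryl ether.

Step 4
Reactants: 7 methyl (E)-4-hydroxycinnamate
Product: 8 methyl (E)-4-(tert-butyldimethylsilyloxy)cinnamate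
Conditions: TBSCl, imidazole, DMF, rt
Reagents that add atoms: tert-butyldimethylsilyl chloride, CC(C)(C)[Si](C)(C)Cl
Why: Standard silylation of an unhindered phenol; a silyl ether is chosen so that ring B is deprotected by the same fluoride treatment as the rest.

Step 5
Reactants: 8 methyl (E)-4-(tert-butyldimethylsilyloxy)cinnamate
Product: 9 (E)-3-[4-(tert-butyldimethylsilyloxy)phenyl]prop-2-en-1-ol
Conditions: i-Bu2AlH (2.5 equiv), CH2Cl2, −78 °C; aq. potassium sodium tartrate
Reagents that add atoms: none
Why: 1,2-Reduction of an α,β-unsaturated ester to the allylic alcohol by an aluminium hydride at low temperature; the alkene geometry and the aryl silyl ether are not affected.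

Step 6
Reactants: 9 (E)-3-[4-(tert-butyldimethylsilyloxy)phenyl]prop-2-en-1-ol
Product: 10 (E)-3-[4-(tert-butyldimethylsilyloxy)phenyl]allyl methyl carbonate
Conditions: ClCO2Me, pyridine, CH2Cl2, 0 °C
Reagents that add atoms: methyl chloroformate, COC(=O)Cl
Why: Acylation of a primary allylic alcohol to the linear methyl carbonate, the usual electrophile for iridium-catalysed allylic substitution.

Step 7
Reactants: 6 1-[3-geranyl-4-(geranyloxy)-2-hydroxy-6-(triisopropylsilyloxy)phenyl]ethanone; 10 (E)-3-[4-(tert-butyldimethylsilyloxy)phenyl]allyl methyl carbonate
Product: 12 1-[2-{(1S)-1-[4-(tert-butyldimethylsilyloxy)phenyl]allyloxy}-3-geranyl-4-(geranyloxy)-6-(triisopropylsilyloxy)phenyl]ethanone, via sodium aryloxide 11 (not isolated)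
Conditions: NaH (1.0 equiv), THF, 0 °C; then 10 (1.3 equiv), [Ir(cod)Cl]2 (2 mol%), (Sa)-binaphthalene-2,2'-diyl N,N-bis[(S)-1-phenylethyl]phosphoramidite (4 mol%, pre-activated with n-PrNH2), THF, rt
Reagents that add atoms: none
Why: Iridium-catalysed asymmetric allylic etherification of an aryloxide with a linear cinnamyl-type carbonate; the cyclometallated iridium–phosphoramidite complex ionises 10 to an allyl complex that the aryloxide attacks at the aryl-bearing terminus, giving the branched ether. The ligand controls the face; the (Sa,Sc,Sc) ligand is expected from the accepted model to give the S ether. One equivalent of pre-formed aryloxide leaves only sodium methyl carbonate, so no free alkoxide meets the silyl ethers, and both ortho positions of the new ether are blocked against Claisen rearrangement.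

Step 8
Reactants: 12 1-[2-{(1S)-1-[4-(tert-butyldimethylsilyloxy)phenyl]allyloxy}-3-geranyl-4-(geranyloxy)-6-(triisopropylsilyloxy)phenyl]ethanone
Product: 13 tert-butyl{1-[2-{(1S)-1-[4-(tert-butyldimethylsilyloxy)phenyl]allyloxy}-3-geranyl-4-(geranyloxy)-6-(triisopropylsilyloxy)phenyl]vinyloxy}dimethylsilane
Conditions: TBSOTf (1.3 equiv), Et3N (3 equiv), CH2Cl2, −78 → 0 °C
Reagents that add atoms: tert-butyldimethylsilyl triflate, CC(C)(C)[Si](C)(C)OS(=O)(=O)C(F)(F)F
Why: Soft enolisation and O-silylation of a methyl ketone with a silyl triflate and a tertiary amine; the acetyl group has only one enolisable position. No free enolate or strong base is present, so the aryl silyl ether cannot migrate and the C2 hydrogen is not removed, and the excess amine buffers the triflate against ionising C2–O1.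

Step 9
Reactants: 13 tert-butyl{1-[2-{(1S)-1-[4-(tert-butyldimethylsilyloxy)phenyl]allyloxy}-3-geranyl-4-(geranyloxy)-6-(triisopropylsilyloxy)phenyl]vinyloxy}dimethylsilane
Product: 14 (2S)-4-(tert-butyldimethylsilyloxy)-2-[4-(tert-butyldimethylsilyloxy)phenyl]-8-geranyl-7-(geranyloxy)-5-(triisopropylsilyloxy)-2H-chromene
Conditions: second-generation Grubbs catalyst (H2IMes)(PCy3)Cl2Ru=CHPh (10 mol%), degassed CH2Cl2 (5 mM), 40 °C, argon sparge, dark
Reagents that add atoms: none
Why: Ring-closing olefin metathesis of a silyl enol ether with a terminal alkene, a known route to cyclic enol ethers and, from ortho-vinylaryl allyl ethers, to 2H-chromenes. The ruthenium benzylidene exchanges onto the only monosubstituted alkene, the vinyl group on C2; the new alkylidene adds across the 1,1-disubstituted C(OSi)=CH2 on C4a with the metal on the CH2 carbon, and cycloreversion of the ruthenacyclobutane gives C3=C4 and Ru=CH2, which releases ethylene on the next turnover. The closure is six-membered (O1, C2, C3, C4, C4a, C8a) with the new double bond inside the ring. No stereocentre is formed; C2 keeps its S configuration because none of its four bonds is touched and the medium is neutral. Of the six C=C bonds of 13 the carbene has five possible partners: the enol ether gives the six-membered ring and regenerates the unhindered methylidene, the proximal alkene of the C8 chain would give a seven-membered benzoxepine only through a trisubstituted alkene and a disubstituted alkylidene, and the other three would give rings of nine or more atoms. Ring size and alkene substitution therefore both favour the chromene; sparging removes ethylene, and 40 °C in the dark limits electrocyclic opening of the 2H-chromene.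

Step 10
Reactants: 14 (2S)-4-(tert-butyldimethylsilyloxy)-2-[4-(tert-butyldimethylsilyloxy)phenyl]-8-geranyl-7-(geranyloxy)-5-(triisopropylsilyloxy)-2H-chromene
Product: 15 (2S)-8-geranyl-7-(geranyloxy)-5-hydroxy-2-(4-hydroxyphenyl)chroman-4-one
Conditions: Bu4NF/AcOH (1:1, 4 equiv), THF, 0 °C → rt; pH 7 buffer work-up
Reagents that add atoms: none
Why: Fluoride-induced cleavage of a silyl enol ether and two aryl silyl ethers in one operation; acetic acid protonates the enolate at C3 and the phenoxides as they form, so ring C cannot open to the chalcone and C2 stays S. No acid strong enough to attack the allyl aryl ether or the trisubstituted alkenes is present.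

## Compound list

1 | 2,4,6-trihydroxyacetophenone | CC(=O)c1c(O)cc(O)cc1O | starting material
2 | geranyl bromide | CC(C)=CCC/C(C)=C/CBr | starting material
3 | 1-(3-geranyl-2,4,6-trihydroxyphenyl)ethanone | CC(=O)c1c(O)cc(O)c(C/C=C(\C)CCC=C(C)C)c1O | intermediate
4 | geraniol | CC(C)=CCC/C(C)=C/CO | starting material
5 | 1-[3-geranyl-4-(geranyloxy)-2,6-dihydroxyphenyl]ethanone | CC(C)=CCC/C(C)=C/COc1cc(O)c(C(C)=O)c(O)c1C/C=C(\C)CCC=C(C)C | intermediate
6 | 1-[3-geranyl-4-(geranyloxy)-2-hydroxy-6-(triisopropylsilyloxy)phenyl]ethanone | CC(C)=CCC/C(C)=C/COc1cc(O[Si](C(C)C)(C(C)C)C(C)C)c(C(C)=O)c(O)c1C/C=C(\C)CCC=C(C)C | intermediate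
7 | methyl (E)-4-hydroxycinnamate | COC(=O)/C=C/c1ccc(O)cc1 | starting material
8 | methyl (E)-4-(tert-butyldimethylsilyloxy)cinnamate | COC(=O)/C=C/c1ccc(O[Si](C)(C)C(C)(C)C)cc1 | intermediate
9 | (E)-3-[4-(tert-butyldimethylsilyloxy)phenyl]prop-2-en-1-ol | OC/C=C/c1ccc(O[Si](C)(C)C(C)(C)C)cc1 | intermediate
10 | (E)-3-[4-(tert-butyldimethylsilyloxy)phenyl]allyl methyl carbonate | COC(=O)OC/C=C/c1ccc(O[Si](C)(C)C(C)(C)C)cc1 | intermediate
11 | sodium 2-acetyl-6-geranyl-5-(geranyloxy)-3-(triisopropylsilyloxy)phenolate | CC(C)=CCC/C(C)=C/COc1cc(O[Si](C(C)C)(C(C)C)C(C)C)c(C(C)=O)c([O-])c1C/C=C(\C)CCC=C(C)C.[Na+] | intermediate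
12 | 1-[2-{(1S)-1-[4-(tert-butyldimethylsilyloxy)phenyl]allyloxy}-3-geranyl-4-(geranyloxy)-6-(triisopropylsilyloxy)phenyl]ethanone | CC(C)=CCC/C(C)=C/COc1cc(O[Si](C(C)C)(C(C)C)C(C)C)c(C(C)=O)c(c1C/C=C(\C)CCC=C(C)C)O[C@H](c1ccc(O[Si](C)(C)C(C)(C)C)cc1)C=C | intermediate
13 | tert-butyl{1-[2-{(1S)-1-[4-(tert-butyldimethylsilyloxy)phenyl]allyloxy}-3-geranyl-4-(geranyloxy)-6-(triisopropylsilyloxy)phenyl]vinyloxy}dimethylsilane | CC(C)=CCC/C(C)=C/COc1cc(O[Si](C(C)C)(C(C)C)C(C)C)c(C(=C)O[Si](C)(C)C(C)(C)C)c(c1C/C=C(\C)CCC=C(C)C)O[C@H](c1ccc(O[Si](C)(C)C(C)(C)C)cc1)C=C | intermediate
14 | (2S)-4-(tert-butyldimethylsilyloxy)-2-[4-(tert-butyldimethylsilyloxy)phenyl]-8-geranyl-7-(geranyloxy)-5-(triisopropylsilyloxy)-2H-chromene | CC(C)=CCC/C(C)=C/COc1cc(O[Si](C(C)C)(C(C)C)C(C)C)c2c(c1C/C=C(\C)CCC=C(C)C)O[C@H](c1ccc(O[Si](C)(C)C(C)(C)C)cc1)C=C2O[Si](C)(C)C(C)(C)C | intermediate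
15 | (2S)-8-geranyl-7-(geranyloxy)-5-hydroxy-2-(4-hydroxyphenyl)chroman-4-one | CC(C)=CCC/C(C)=C/COc1cc(O)c2c(c1C/C=C(\C)CCC=C(C)C)O[C@H](c1ccc(O)cc1)CC2=O | target

## Step count and least certain steps

Total step count: 10. Longest linear sequence: 7 steps (steps 1, 2, 3, 7, 8, 9, 10; the ring B branch, steps 4–6 followed by 7–10, is equally long).

**Step 9 (key step).** Three processes could spoil it.
- Diversion of the alkylidene: it may close onto the proximal alkene of the C8 chain (seven-membered closure with loss of the chain end), or it may stall at the hindered enol ether.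
- Double-bond migration: ruthenium hydride formed by catalyst decay could move the vinyl double bond toward C2 and destroy the stereocentre. A catalytic amount of 1,4-benzoquinone is the usual countermeasure.
- Thermal ring opening: reversible electrocyclic opening of the electron-rich 2H-chromene product would erode the enantiomeric purity if the mixture is heated long.

The fallback gives up the metathesis and introduces C2 by conjugate addition; it sets out from 6. Heating with N,N-dimethylformamide dimethyl acetal should give the enaminone (E)-3-(dimethylamino)-1-[3-geranyl-4-(geranyloxy)-2-hydroxy-6-(triisopropylsilyloxy)phenyl]prop-2-en-1-one F1. Warm acetic acid should close it through its only free hydroxyl to 8-geranyl-7-(geranyloxy)-5-(triisopropylsilyloxy)-4H-chromen-4-one F2. Enantioselective conjugate addition of 4-hydroxyphenylboronic acid, with Pd(OCOCF3)2 and the tert-butyl-PyOx enantiomer that delivers the 2S series, should give (2S)-8-geranyl-7-(geranyloxy)-2-(4-hydroxyphenyl)-5-(triisopropylsilyloxy)chroman-4-one F3. The Bu4NF/AcOH treatment of step 10 then removes the last silyl group, and the fallback comes back to the route at 15.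

**Step 7.** The aryloxide is flanked on both sides and chelated to the acetyl group, so attack on the allyl complex may be slow. The product has a good aryloxide leaving group on a carbon that is both allylic and para-oxygenated benzylic, so the catalyst may re-ionise it, with loss of enantiomeric purity and drift to the linear ether. C-allylation at the unsubstituted ring carbon para to the aryloxide oxygen (the future C6) is a further competing process. Short reaction times at room temperature are the first defence.

The fallback separates the enantioselective event from the bond to the hindered phenol; it sets out from 10. The same iridium chemistry, with KHCO3 as a hydroxide equivalent and the mirror-image (Ra,Rc,Rc) ligand, should give the branched alcohol (1R)-1-[4-(tert-butyldimethylsilyloxy)phenyl]prop-2-en-1-ol F4. A Mitsunobu reaction of F4 with 6 (PPh3, DIAD, toluene, 0 °C) then forms O1–C2 with inversion and comes back to the route at 12.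

**Step 1.** The phloroglucinol anion is ambident, so poor site selectivity (oxygen against carbon, mono- against dialkylation) may leave little of 3.

The fallback reverses the order of the two geranylations; it sets out from 1. A Mitsunobu reaction with 4 at the unchelated para-hydroxyl should give 1-[4-(geranyloxy)-2,6-dihydroxyphenyl]ethanone F5. ortho-C-Alkylation of its sodium salt with 2 in toluene (NaH), where the tight ion pair directs the allylic bromide to one of two equivalent ring carbons, then comes back to the route at 5, bypassing 3.

**Step 10.** The fluoride-generated enolate may expel the C8a oxygen before it is protonated; ring opening to the chalcone and unselective reclosure would epimerise C2. Incomplete cleavage of the hindered aryl silyl ether next to the carbonyl is the lesser risk.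

The fallback unveils the ketone without ever forming an enolate; it sets out from 14. Aqueous acetic acid in THF should hydrolyse only the enol silyl ether, by protonation at C3, to (2S)-2-[4-(tert-butyldimethylsilyloxy)phenyl]-8-geranyl-7-(geranyloxy)-5-(triisopropylsilyloxy)chroman-4-one F6. HF·pyridine in THF then removes the two aryl silyl groups under acidic fluoride conditions and comes back to the route at 15.

## Further compounds

F1 | step 9 | (E)-3-(dimethylamino)-1-[3-geranyl-4-(geranyloxy)-2-hydroxy-6-(triisopropylsilyloxy)phenyl]prop-2-en-1-one | CC(C)=CCC/C(C)=C/COc1cc(O[Si](C(C)C)(C(C)C)C(C)C)c(C(=O)/C=C/N(C)C)c(O)c1C/C=C(\C)CCC=C(C)C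
F2 | step 9 | 8-geranyl-7-(geranyloxy)-5-(triisopropylsilyloxy)-4H-chromen-4-one | CC(C)=CCC/C(C)=C/COc1cc(O[Si](C(C)C)(C(C)C)C(C)C)c2c(c1C/C=C(\C)CCC=C(C)C)occc2=O
F3 | step 9 | (2S)-8-geranyl-7-(geranyloxy)-2-(4-hydroxyphenyl)-5-(triisopropylsilyloxy)chroman-4-one | CC(C)=CCC/C(C)=C/COc1cc(O[Si](C(C)C)(C(C)C)C(C)C)c2c(c1C/C=C(\C)CCC=C(C)C)O[C@H](c1ccc(O)cc1)CC2=O
F4 | step 7 | (1R)-1-[4-(tert-butyldimethylsilyloxy)phenyl]prop-2-en-1-ol | O[C@@H](c1ccc(O[Si](C)(C)C(C)(C)C)cc1)C=C
F5 | step 1 | 1-[4-(geranyloxy)-2,6-dihydroxyphenyl]ethanone | CC(C)=CCC/C(C)=C/COc1cc(O)c(C(C)=O)c(O)c1
F6 | step 10 | (2S)-2-[4-(tert-butyldimethylsilyloxy)phenyl]-8-geranyl-7-(geranyloxy)-5-(triisopropylsilyloxy)chroman-4-one | CC(C)=CCC/C(C)=C/COc1cc(O[Si](C(C)C)(C(C)C)C(C)C)c2c(c1C/C=C(\C)CCC=C(C)C)O[C@H](c1ccc(O[Si](C)(C)C(C)(C)C)cc1)CC2=O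
A1 | alternative 1 | 8-geranyl-7-(geranyloxy)-4-methylene-5-(triisopropylsilyloxy)-2-[4-(triisopropylsilyloxy)phenyl]-4H-1,3-benzodioxine (racemic) | CC(C)=CCC/C(C)=C/COc1cc(O[Si](C(C)C)(C(C)C)C(C)C)c2c(c1C/C=C(\C)CCC=C(C)C)OC(c1ccc(O[Si](C(C)C)(C(C)C)C(C)C)cc1)OC2=C
A2 | alternative 1 | (2S)-8-geranyl-7-(geranyloxy)-5,4'-bis(triisopropylsilyloxy)flavanone | CC(C)=CCC/C(C)=C/COc1cc(O[Si](C(C)C)(C(C)C)C(C)C)c2c(c1C/C=C(\C)CCC=C(C)C)O[C@H](c1ccc(O[Si](C(C)C)(C(C)C)C(C)C)cc1)CC2=O
A3 | alternative 2 | 3-(methoxymethoxy)cyclobut-2-en-1-one | COCOC1=CC(=O)C1
A4 | alternative 2 | triisopropyl{[(4E)-5,9-dimethyldeca-4,8-dien-1-yn-1-yl]oxy}silane | CC(C)=CCC/C(C)=C/CC#CO[Si](C(C)C)(C(C)C)C(C)C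
A5 | alternative 2 | 2-geranyl-5-(methoxymethoxy)-3-(triisopropylsilyloxy)phenol | Oc1cc(OCOC)cc(O[Si](C(C)C)(C(C)C)C(C)C)c1C/C=C(\C)CCC=C(C)C
A6 | alternative 3 | tert-butyl 4-{(2S)-2-[4-(tert-butyldimethylsilyloxy)phenyl]-4-oxo-3,4-dihydro-2H-pyran-6-yl}-4-geranyl-3-oxobutanoate (chain C4 unspecified) | CC(C)=CCC/C(C)=C/CC(C(=O)CC(=O)OC(C)(C)C)C1=CC(=O)C[C@@H](c2ccc(O[Si](C)(C)C(C)(C)C)cc2)O1
A7 | alternative 3 | (2S)-8-geranyl-5,7-dihydroxy-4'-(tert-butyldimethylsilyloxy)flavanone | Oc1cc(O)c2c(c1C/C=C(\C)CCC=C(C)C)O[C@H](c1ccc(O[Si](C)(C)C(C)(C)C)cc1)CC2=O
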